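# Proposed synthesis of 1-[4-hydroxy-2-methoxy-3-(3-methylbut-2-enyl)phenyl]-3-[4-hydroxy-3-(3-methylbut-2-enyl)phenyl]propane-1,3-dione (16)

## The problem

The target is a 1,3-diarylpropane-1,3-dione. C1 of the chain carries ring A (4-hydroxy-2-methoxy-3-prenylphenyl) and C3 carries ring B (4-hydroxy-3-prenylphenyl, bonded through C1'). No ring has to be closed and there is no stereocentre or stereogenic double bond, so the task is bond construction, arene regiochemistry and functional-group survival. Ring A is a 1,2,3,4-substituted benzene whose prenyl group sits between two oxygens that must be told apart: O2 is methylated and O4 is free. Both prenyl groups lie ortho to a phenolic hydroxyl. Acids strong enough for Friedel–Crafts chemistry would therefore close them to 2,2-dimethylchromans or add across the trisubstituted alkenes, and hydrogenation and electrophilic halogen are ruled out by the same alkenes. The 1,3-diketone has an acidic, metal-chelating C2 methylene and is open to retro-Claisen cleavage, so it is best revealed last. The feature that allows a late, neutral union is that C3 is a carbonyl carbon bonded directly to C1' of ring B. Such an aryl–acyl bond can be made from an acyl–sulfur bond and an aryl–boron bond under palladium and copper without acid or base, while the C2 methylene is hidden as an enol ether on C1.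

## Retrosynthesis

**16 from 15.** The last cut is at three O–CH2OMe acetal bonds: the two phenols and the C1 enol oxygen are all carried as methoxymethyl (MOM) ethers in 15. A methyl enol ether was weighed for C1. It needs hydrolytic attack of water at a hindered vinylogous ester carbon under more forcing acid, which is the condition the o-prenylphenols tolerate least, and its formation from a β-keto thioester competes with C-methylation. The enol MOM ether forms O-selectively and falls off by acetal cleavage, leaving the oxygen on C1. Compound 15 has no acidic or chelating site. The forward step must cleave three acetals faster than a freed phenol can add to its neighbouring alkene.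

**15 from 8 and 14.** The C3–C1' bond is cut, giving the enol-ether-masked β-keto thioester 8 and the ring B boronic acid 14. The neighbouring options are weaker for this target:
- Friedel–Crafts acylation at the same bond needs acid and is excluded by the prenyl groups.
- Aryllithium addition to an acyl donor is strongly basic and can add twice or in conjugate fashion.
- A crossed Claisen condensation of ketone 5 with a ring B benzoate moves the cut to C2–C3. It is workable, but it is an equilibrium under strong base with an electron-rich, sluggish ester.

The thioester–boronic acid coupling is neutral and splits the molecule into two halves of similar size. The forward reaction must activate the C–S bond selectively and leave two prenyl groups and three acetals alone.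

**8 from 7, and 7 from 5 and 6.** The enol O–CH2 bond is cut first, then the C2–C3 bond. C3 comes from S,S-diethyl dithiocarbonate 6, a carbonyl carbon with two sulfur leaving groups. The enolate of 5 displaces one, and the other is kept as the handle for the key step. Building the same fragment from a ring A benzoic acid and a malonic half thioester would need a different ring A starting material. The acetophenone 5 already holds C1 and C2.

**5 from 4, 3, and 1 with 2.** Ring A is simplified by removing the O2 methyl (5 to 4), the O4 MOM group (4 to 3) and the prenyl group (3 to 2,4-dihydroxyacetophenone 1 and prenyl bromide 2). The order is set by the chelated 2-OH: it stays inert while O4 is protected and is methylated afterwards, which differentiates the two oxygens without extra steps. The forward prenylation must favour C3 over C5 and over oxygen.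

**14 from 11, 10, and 9 with 2.** The C–B bond is traced to the bromide 11, the MOM ether to phenol 10, and the prenyl group to 4-bromophenol 9 and 2. Bromine blocks the para position during ortho-prenylation and then serves as the site of metalation.

## Roads not taken

**Alternative 1:** Ring A would be built last by a Diels–Alder benzannulation. The diene A2 (1,1-dimethoxy-2-prenyl-3-silyloxybutadiene) would add across the terminal alkyne of the cross-conjugated diynone A3. This forms the C1–C2 and C5–C6 bonds of ring A, and 1,4-loss of methanol aromatises the adduct to the aryl ynone A1. Hydration of the alkyne and desilylation would then lead to 16.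
- Merit: the 2-methoxy, 3-prenyl, 4-oxygen pattern of ring A is written into the diene. The plan is therefore better than the chosen one at the point where the chosen one is weakest, the unselective C3-prenylation of 1. The cycloaddition regiochemistry is also well defined, since the nucleophilic CH2 terminus of A2 attacks the alkyne β-carbon.
- Weak points: A2 is an unknown, hydrolytically fragile ketene acetal that needs several steps. A3 is a double Michael acceptor with two competing alkynes. The ynone must still be hydrated in the presence of two prenyl alkenes. The step count is clearly higher.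
- Comparison: the chosen plan has a short ring A sequence from a cheap acetophenone that already contains C1 and C2, and the prenylation loss falls on the first step.

**Alternative 2:** The diketone would be carried as an isoxazole. Zerovalent palladium would couple the ring A bromide A5 with the 5-stannyl-3-arylisoxazole A6 in a Stille reaction, forming the bond from ring A C1 to the future carbonyl carbon and giving A4. The N–O bond would then be cleaved reductively and the nitrogen hydrolysed off.
- Merit: the isoxazole is a sturdier mask than any enol ether. It is inert to base, organometallics and chromatography, and in this respect it is better than the enol MOM ether of 8. Stille coupling is dependable, and A6 should come from a regioselective nitrile oxide–alkyne cycloaddition.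
- Weak points: A5 is an electron-rich bromide flanked by a methoxy group, so oxidative addition is slow. Making A5 is awkward, because electrophilic bromination cannot be done with the prenyl alkene present and prenylation by ortho-lithiation cannot be done with the bromide present. Nitrile oxide generation uses electrophilic chlorine near a prenyl group. Unmasking cannot use hydrogenation and adds operations after the coupling. Stoichiometric tin must be removed.
- Comparison: the chosen plan has one step after the coupling, uses no tin, and needs no halogenation of a prenylated arene.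

**Alternative 3:** The C2 methylene would be inserted last. Me3SiCHN2 would add to one carbonyl of the unsymmetrical benzil A8 under Sc(OTf)3, the neighbouring acyl group would migrate with loss of N2, and the bis-MOM diketone A7 would result after loss of silicon.
- Merit: attack at either carbonyl followed by acyl shift gives the same 1,3-diketone, so the insertion has no regiochemical issue. On paper this is the most direct route to the carbon skeleton.
- Weak points: acyl migration must beat aryl migration and epoxide formation. The enolisable product can react again with the diazo reagent. Sc(OTf)3 is a Lewis acid in the presence of MOM ethers and prenyl groups. A8 has no mild source, since routes through alkyne or benzylic oxidation clash with the two prenyl alkenes.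
- Comparison: every bond-forming step of the chosen plan belongs to a reaction type already established for its substrate class, and no Lewis acid is used.

Key step: step 9

Remark on the chemistry: enol ethers 8 and 15 are drawn as the (Z) isomers expected from O-alkylation of a chelated sodium enolate. Either geometry serves, because the enol ether is cleaved in step 10. The target is written as the diketone, although it should exist largely as its chelated enol tautomer.

## Route

Step 1
Reactants: 1 2,4-dihydroxyacetophenone; 2 1-bromo-3-methylbut-2-ene (prenyl bromide)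
Product: 3 1-[2,4-dihydroxy-3-(3-methylbut-2-enyl)phenyl]ethanone
Conditions: KOH (10% aq), 0 °C to rt
Reagents that add atoms: none
Why: C-alkylation of a resorcinol-type phenoxide in water, where hydrogen bonding to oxygen steers attack through carbon; C3 between the two oxygens is the most electron-rich carbon, and this direct prenylation is known for this ketone, the C5 isomer and O-prenyl ether being removed by chromatography.

Step 2
Reactants: 3 1-[2,4-dihydroxy-3-(3-methylbut-2-enyl)phenyl]ethanone
Product: 4 1-[2-hydroxy-4-(methoxymethoxy)-3-(3-methylbut-2-enyl)phenyl]ethanone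
Conditions: MOMCl (1.1 equiv), K2CO3, acetone, rt
Reagents that add atoms: chloromethyl methyl ether (MOMCl), COCCl
Why: Williamson-type acetal formation at the more acidic, unhindered 4-OH; the 2-OH is held in a hydrogen bond to the acetyl carbonyl and is not touched by the weak base.

Step 3
Reactants: 4 1-[2-hydroxy-4-(methoxymethoxy)-3-(3-methylbut-2-enyl)phenyl]ethanone
Product: 5 1-[2-methoxy-4-(methoxymethoxy)-3-(3-methylbut-2-enyl)phenyl]ethanone
Conditions: MeI, K2CO3, DMF, 40 °C
Reagents that add atoms: iodomethane, CI
Why: Williamson methylation of the only remaining hydroxyl; the polar solvent opens the chelate and carbonate is too weak to enolise the ketone, so C-methylation is not expected.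

Step 4
Reactants: 5 1-[2-methoxy-4-(methoxymethoxy)-3-(3-methylbut-2-enyl)phenyl]ethanone; 6 S,S-diethyl dithiocarbonate
Product: 7 S-ethyl 3-[2-methoxy-4-(methoxymethoxy)-3-(3-methylbut-2-enyl)phenyl]-3-oxopropanethioate
Conditions: NaH (2.5 equiv), 6 (1.5 equiv), DME, rt to 60 °C, slow addition of 5; then AcOH
Reagents that add atoms: none
Why: Claisen-type thiocarboxylation of a ketone enolate with an S,S-dialkyl dithiocarbonate, a known route to β-keto thioesters; one ethanethiolate is displaced, deprotonation of the product drives the reaction, and slow addition of 5 to base and 6 keeps self-aldol condensation down.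

Step 5
Reactants: 7 S-ethyl 3-[2-methoxy-4-(methoxymethoxy)-3-(3-methylbut-2-enyl)phenyl]-3-oxopropanethioate
Product: 8 S-ethyl (Z)-3-(methoxymethoxy)-3-[2-methoxy-4-(methoxymethoxy)-3-(3-methylbut-2-enyl)phenyl]prop-2-enethioate
Conditions: NaH, THF, 0 °C; MOMCl, 0 °C to rt
Reagents that add atoms: chloromethyl methyl ether (MOMCl), COCCl
Why: O-alkylation of a β-dicarbonyl enolate by the hard electrophile chloromethyl methyl ether (enol MOM ether formation); the chelated sodium enolate should give mainly the (Z) isomer, and any (E) isomer is carried along because both converge in step 10.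

Step 6
Reactants: 9 4-bromophenol; 2 1-bromo-3-methylbut-2-ene (prenyl bromide)
Product: 10 4-bromo-2-(3-methylbut-2-enyl)phenol
Conditions: NaH, toluene, 0 °C; prenyl bromide, rt
Reagents that add atoms: none
Why: ortho-C-alkylation of a sodium phenoxide as a tight ion pair in a non-polar solvent, a standard route to o-prenylphenols; bromine blocks the para position and SN2 attack at the primary carbon gives the linear prenyl group.

Step 7
Reactants: 10 4-bromo-2-(3-methylbut-2-enyl)phenol
Product: 11 4-bromo-1-(methoxymethoxy)-2-(3-methylbut-2-enyl)benzene
Conditions: NaH, THF, 0 °C; MOMCl, 0 °C to rt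
Reagents that add atoms: chloromethyl methyl ether (MOMCl), COCCl
Why: Williamson-type MOM protection of the phenol, needed before halogen–lithium exchange and matched to the protecting groups of ring A.

Step 8
Reactants: 11 4-bromo-1-(methoxymethoxy)-2-(3-methylbut-2-enyl)benzene
Product: 14 [4-(methoxymethoxy)-3-(3-methylbut-2-enyl)phenyl]boronic acid, via aryllithium 12 (not isolated), via lithium aryltriisopropoxyborate 13 (not isolated)
Conditions: n-BuLi, THF, −78 °C; B(OiPr)3, −78 °C to rt; aq NH4Cl
Reagents that add atoms: triisopropyl borate, CC(C)OB(OC(C)C)OC(C)C; water, O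
Why: Bromine–lithium exchange at −78 °C outruns ortho-lithiation next to the MOM ether; the aryllithium is trapped by the borate and the boronate is hydrolysed near neutral pH, which the MOM ether tolerates (lithiation–borylation).

Step 9
Reactants: 8 S-ethyl (Z)-3-(methoxymethoxy)-3-[2-methoxy-4-(methoxymethoxy)-3-(3-methylbut-2-enyl)phenyl]prop-2-enethioate; 14 [4-(methoxymethoxy)-3-(3-methylbut-2-enyl)phenyl]boronic acid
Product: 15 (Z)-3-(methoxymethoxy)-3-[2-methoxy-4-(methoxymethoxy)-3-(3-methylbut-2-enyl)phenyl]-1-[4-(methoxymethoxy)-3-(3-methylbut-2-enyl)phenyl]prop-2-en-1-one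
Conditions: Pd2(dba)3 (2.5 mol %), tri(2-furyl)phosphine (15 mol %), CuTC (copper thiophene-2-carboxylate, CuO2CC4H3S, monovalent copper; 1.6 equiv), 14 (1.5 equiv), THF, 50 °C, argon
Reagents that add atoms: none
Why: Zerovalent palladium inserts into the C(=O)–S bond of 8. The monovalent copper carboxylate then binds the sulfur on palladium while its carboxylate oxygen coordinates boron, so the aryl group of 14 passes to palladium without added base and copper ethanethiolate acts as the sulfur sink. Reductive elimination forms the C3–C1' bond and returns zerovalent palladium. The closest known reaction type is the Liebeskind–Srogl ketone synthesis from thiol esters, α,β-unsaturated ones included, and arylboronic acids. No ring closes and no stereocentre is formed; the (Z) enol ether geometry should be retained but is of no consequence. The step needs chemoselective acyl C–S activation with substitution at the acyl carbon and not conjugate arylation, which the thiophilic copper carboxylate and the hindered, donor-substituted enol carbon secure. Masking C1–C2 as the enol ether removes the acidic methylene that would otherwise bind copper as a chelated enolate, and the neutral medium leaves the aryl MOM ethers and both prenyl groups alone. An excess of 14 under strict exclusion of air covers losses to protodeboronation and oxidative homocoupling.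

Step 10
Reactants: 15 (Z)-3-(methoxymethoxy)-3-[2-methoxy-4-(methoxymethoxy)-3-(3-methylbut-2-enyl)phenyl]-1-[4-(methoxymethoxy)-3-(3-methylbut-2-enyl)phenyl]prop-2-en-1-one
Product: 16 1-[4-hydroxy-2-methoxy-3-(3-methylbut-2-enyl)phenyl]-3-[4-hydroxy-3-(3-methylbut-2-enyl)phenyl]propane-1,3-dione
Conditions: HCl (2 M aq)/MeOH (1:5), 40 °C
Reagents that add atoms: none
Why: Acid-catalysed acetal cleavage of all three MOM ethers in methanol, with the methoxymethyl cations captured as dimethoxymethane; the freed C1 enol is the tautomer of the 1,3-diketone, so no water has to add. Dilute acid at mild temperature is precedented for MOM removal from o-prenylphenols without chroman formation, and the 2-methoxy group rules out flavone-type cyclisation.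

## Compound list

1 | 2,4-dihydroxyacetophenone | CC(=O)c1ccc(O)cc1O | starting material
2 | 1-bromo-3-methylbut-2-ene (prenyl bromide) | CC(C)=CCBr | starting material
3 | 1-[2,4-dihydroxy-3-(3-methylbut-2-enyl)phenyl]ethanone | CC(=O)c1ccc(O)c(CC=C(C)C)c1O | intermediate
4 | 1-[2-hydroxy-4-(methoxymethoxy)-3-(3-methylbut-2-enyl)phenyl]ethanone | CC(=O)c1ccc(OCOC)c(CC=C(C)C)c1O | intermediate
5 | 1-[2-methoxy-4-(methoxymethoxy)-3-(3-methylbut-2-enyl)phenyl]ethanone | CC(=O)c1ccc(OCOC)c(CC=C(C)C)c1OC | intermediate
6 | S,S-diethyl dithiocarbonate | CCSC(=O)SCC | starting material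
7 | S-ethyl 3-[2-methoxy-4-(methoxymethoxy)-3-(3-methylbut-2-enyl)phenyl]-3-oxopropanethioate | CCSC(=O)CC(=O)c1ccc(OCOC)c(CC=C(C)C)c1OC | intermediate
8 | S-ethyl (Z)-3-(methoxymethoxy)-3-[2-methoxy-4-(methoxymethoxy)-3-(3-methylbut-2-enyl)phenyl]prop-2-enethioate | CCSC(=O)/C=C(\OCOC)c1ccc(OCOC)c(CC=C(C)C)c1OC | intermediate
9 | 4-bromophenol | Oc1ccc(Br)cc1 | starting material
10 | 4-bromo-2-(3-methylbut-2-enyl)phenol | Oc1ccc(Br)cc1CC=C(C)C | intermediate
11 | 4-bromo-1-(methoxymethoxy)-2-(3-methylbut-2-enyl)benzene | COCOc1ccc(Br)cc1CC=C(C)C | intermediate
12 | [4-(methoxymethoxy)-3-(3-methylbut-2-enyl)phenyl]lithium | [Li]c1ccc(OCOC)c(CC=C(C)C)c1 | intermediate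
13 | lithium [4-(methoxymethoxy)-3-(3-methylbut-2-enyl)phenyl]tri(propan-2-yloxy)borate | [Li+].CC(C)O[B-](OC(C)C)(OC(C)C)c1ccc(OCOC)c(CC=C(C)C)c1 | intermediate
14 | [4-(methoxymethoxy)-3-(3-methylbut-2-enyl)phenyl]boronic acid | OB(O)c1ccc(OCOC)c(CC=C(C)C)c1 | intermediate
15 | (Z)-3-(methoxymethoxy)-3-[2-methoxy-4-(methoxymethoxy)-3-(3-methylbut-2-enyl)phenyl]-1-[4-(methoxymethoxy)-3-(3-methylbut-2-enyl)phenyl]prop-2-en-1-one | COCOc1ccc(C(=O)/C=C(\OCOC)c2ccc(OCOC)c(CC=C(C)C)c2OC)cc1CC=C(C)C | intermediate
16 | 1-[4-hydroxy-2-methoxy-3-(3-methylbut-2-enyl)phenyl]-3-[4-hydroxy-3-(3-methylbut-2-enyl)phenyl]propane-1,3-dione | COc1c(C(=O)CC(=O)c2ccc(O)c(CC=C(C)C)c2)ccc(O)c1CC=C(C)C | target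

## Step count and risks

Total steps: 10. Longest linear sequence: 7 (steps 1 to 5, then 9 and 10). The ring B branch (steps 6 to 8) joins at step 9.

**Step 9 (key step).** Oxidative addition into the C–S bond of a donor-substituted S-alkyl enethioate may be slow. Protodeboronation and oxidative homocoupling of the electron-rich boronic acid could then use up the aryl partner, or copper could deliver the aryl group in conjugate fashion. Fallback: a Fukuyama-type acyl coupling, for which S-ethyl thioesters are the usual substrates. It sets out from 11 and 8. Bromide 11 is lithiated to 12 as in step 8 and transmetalated with ZnCl2 to chlorido[4-(methoxymethoxy)-3-(3-methylbut-2-enyl)phenyl]zinc F1. F1 is coupled with 8 under PdCl2(PPh3)2 in THF–toluene at rt. This needs neither copper nor boron, and the route is rejoined at 15.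

**Step 1.** The C3-selectivity of the phenoxide alkylation may be poor, with C5-alkylation, O-alkylation and double alkylation eroding the return. Fallback: a rearrangement route from 1. The 4-OH is etherified with 3-chloro-3-methylbut-1-yne (K2CO3, KI, CuI, acetone) to 1-[2-hydroxy-4-(2-methylbut-3-yn-2-yloxy)phenyl]ethanone F2. The alkyne is half-reduced (H2, Pd/CaCO3 poisoned with Pb(OAc)2, quinoline) to 1-[2-hydroxy-4-(2-methylbut-3-en-2-yloxy)phenyl]ethanone F3. F3 is heated in N,N-diethylaniline. The aromatic Claisen rearrangement inverts the allyl unit to a prenyl group and is directed to C3 by the bond fixation of the chelated 2-hydroxy ketone, so the route is rejoined at 3.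

**Step 4.** Enolate self-condensation of the aryl methyl ketone and incomplete acyl transfer from the dithiocarbonate may compete. Fallback from 5:
- Methoxycarbonylation with NaH and dimethyl carbonate in toluene gives methyl 3-[2-methoxy-4-(methoxymethoxy)-3-(3-methylbut-2-enyl)phenyl]-3-oxopropanoate F4.
- NaH and MOMCl give methyl (Z)-3-(methoxymethoxy)-3-[2-methoxy-4-(methoxymethoxy)-3-(3-methylbut-2-enyl)phenyl]prop-2-enoate F5.
- LiOH in THF–MeOH–H2O gives (Z)-3-(methoxymethoxy)-3-[2-methoxy-4-(methoxymethoxy)-3-(3-methylbut-2-enyl)phenyl]prop-2-enoic acid F6, which cannot decarboxylate because the ketone is masked.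
- Steglich thioesterification with ethanethiol (DCC, DMAP, CH2Cl2) rejoins the route at 8.

**Step 6.** O-alkylation and 2,6-dialkylation may compete with the ortho-C-alkylation. Fallback from 9:
- Etherification with 3-chloro-3-methylbut-1-yne (DBU, CuCl2 cat., MeCN) gives 1-bromo-4-(2-methylbut-3-yn-2-yloxy)benzene F7.
- Half-reduction (H2, Pd/CaCO3 poisoned with Pb(OAc)2, quinoline) gives 1-bromo-4-(2-methylbut-3-en-2-yloxy)benzene F8.
- Thermal aromatic Claisen rearrangement delivers the prenyl group to the ortho carbon and rejoins the route at 10.

**Step 10.** As the phenols are freed, acid-induced ring closure onto the neighbouring prenyl alkenes (chroman formation) or addition of methanol across them may compete with acetal cleavage. Fallback from 15, in two stages, so that a free phenol never meets a Brønsted acid: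
- PPTS in wet acetone at rt removes only the far more labile enol MOM ether. The product is 1-[2-methoxy-4-(methoxymethoxy)-3-(3-methylbut-2-enyl)phenyl]-3-[4-(methoxymethoxy)-3-(3-methylbut-2-enyl)phenyl]propane-1,3-dione F9, the same compound as A7.
- ZnBr2 and propane-1-thiol in CH2Cl2 at 0 °C then cleave the two aryl MOM ethers by Lewis acid activation and thiol capture of the methoxymethyl group. The phenols are held as zinc phenoxides until work-up, and the route is rejoined at 16.

## Further compounds

F1 | step 9 | chlorido[4-(methoxymethoxy)-3-(3-methylbut-2-enyl)phenyl]zinc | Cl[Zn]c1ccc(OCOC)c(CC=C(C)C)c1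
F2 | step 1 | 1-[2-hydroxy-4-(2-methylbut-3-yn-2-yloxy)phenyl]ethanone | CC(=O)c1ccc(OC(C)(C)C#C)cc1O
F3 | step 1 | 1-[2-hydroxy-4-(2-methylbut-3-en-2-yloxy)phenyl]ethanone | CC(=O)c1ccc(OC(C)(C)C=C)cc1O
F4 | step 4 | methyl 3-[2-methoxy-4-(methoxymethoxy)-3-(3-methylbut-2-enyl)phenyl]-3-oxopropanoate | COC(=O)CC(=O)c1ccc(OCOC)c(CC=C(C)C)c1OC
F5 | step 4 | methyl (Z)-3-(methoxymethoxy)-3-[2-methoxy-4-(methoxymethoxy)-3-(3-methylbut-2-enyl)phenyl]prop-2-enoate | COC(=O)/C=C(\OCOC)c1ccc(OCOC)c(CC=C(C)C)c1OC
F6 | step 4 | (Z)-3-(methoxymethoxy)-3-[2-methoxy-4-(methoxymethoxy)-3-(3-methylbut-2-enyl)phenyl]prop-2-enoic acid | OC(=O)/C=C(\OCOC)c1ccc(OCOC)c(CC=C(C)C)c1OC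
F7 | step 6 | 1-bromo-4-(2-methylbut-3-yn-2-yloxy)benzene | C#CC(C)(C)Oc1ccc(Br)cc1
F8 | step 6 | 1-bromo-4-(2-methylbut-3-en-2-yloxy)benzene | C=CC(C)(C)Oc1ccc(Br)cc1
F9 | step 10 | 1-[2-methoxy-4-(methoxymethoxy)-3-(3-methylbut-2-enyl)phenyl]-3-[4-(methoxymethoxy)-3-(3-methylbut-2-enyl)phenyl]propane-1,3-dione | COCOc1ccc(C(=O)CC(=O)c2ccc(OCOC)c(CC=C(C)C)c2)c(OC)c1CC=C(C)C
A1 | alternative 1 | 1-[4-(tert-butyldimethylsilyloxy)-2-methoxy-3-(3-methylbut-2-enyl)phenyl]-3-[4-(tert-butyldimethylsilyloxy)-3-(3-methylbut-2-enyl)phenyl]prop-2-yn-1-one | COc1c(C(=O)C#Cc2ccc(O[Si](C)(C)C(C)(C)C)c(CC=C(C)C)c2)ccc(O[Si](C)(C)C(C)(C)C)c1CC=C(C)C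
A2 | alternative 1 | tert-butyl-[3-(dimethoxymethylidene)-6-methylhepta-1,5-dien-2-yl]oxy-dimethylsilane (1,1-dimethoxy-2-prenyl-3-silyloxybutadiene) | C=C(O[Si](C)(C)C(C)(C)C)C(CC=C(C)C)=C(OC)OC
A3 | alternative 1 | 1-[4-(tert-butyldimethylsilyloxy)-3-(3-methylbut-2-enyl)phenyl]penta-1,4-diyn-3-one | C#CC(=O)C#Cc1ccc(O[Si](C)(C)C(C)(C)C)c(CC=C(C)C)c1
A4 | alternative 2 | 5-[2-methoxy-4-(methoxymethoxy)-3-(3-methylbut-2-enyl)phenyl]-3-[4-(methoxymethoxy)-3-(3-methylbut-2-enyl)phenyl]-1,2-oxazole | COCOc1ccc(-c2cc(-c3ccc(OCOC)c(CC=C(C)C)c3)no2)c(OC)c1CC=C(C)C
A5 | alternative 2 | 1-bromo-2-methoxy-4-(methoxymethoxy)-3-(3-methylbut-2-enyl)benzene | COCOc1ccc(Br)c(OC)c1CC=C(C)C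
A6 | alternative 2 | tributyl-[3-[4-(methoxymethoxy)-3-(3-methylbut-2-enyl)phenyl]-1,2-oxazol-5-yl]stannane | CCCC[Sn](CCCC)(CCCC)c1cc(-c2ccc(OCOC)c(CC=C(C)C)c2)no1
A7 | alternative 3 | 1-[2-methoxy-4-(methoxymethoxy)-3-(3-methylbut-2-enyl)phenyl]-3-[4-(methoxymethoxy)-3-(3-methylbut-2-enyl)phenyl]propane-1,3-dione | COCOc1ccc(C(=O)CC(=O)c2ccc(OCOC)c(CC=C(C)C)c2)c(OC)c1CC=C(C)C
A8 | alternative 3 | 1-[2-methoxy-4-(methoxymethoxy)-3-(3-methylbut-2-enyl)phenyl]-2-[4-(methoxymethoxy)-3-(3-methylbut-2-enyl)phenyl]ethane-1,2-dione | COCOc1ccc(C(=O)C(=O)c2ccc(OCOC)c(CC=C(C)C)c2)c(OC)c1CC=C(C)C
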